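**Plan**
1. Cuts: the ten O-benzyl groups and the C8 bromine of ring D come off last, and C3–OH of the upper unit goes back to C3–B. Ring C of the upper flavan is then cut at C4a–C4 and at C2–C3, which gives mixed acetal 5 (rings A and B) and the (Z)-alkenyl MIDA boronate 14 that carries the whole gallocatechin unit on the future C4. Compound 14 is cut at its aryl–vinyl bond.
2. Forward: 5 is made in two steps from the aldehyde. (+)-Gallocatechin is benzylated, brominated at C8, iodinated at C6 and vinylated (Negishi) to 14. A catalytic asymmetric oxa-Povarov [4+2] then closes ring C and joins the two halves, followed by boronate oxidation and one hydrogenolysis.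
3. Enabling feature: C4a of the resorcinol ring A is ortho to O1 and para to O7, so the aryl oxocarbenium ion (C4a=C8a–O1=C2) is a cationic 2-oxadiene. C4 is benzylic to the phloroglucinol ring D, which stabilizes the cation left when C3 attacks C2. Boron on C3 is a masked hydroxyl that makes C3 the nucleophilic terminus.
4. Stereochemistry: the lower unit (2R,3S) comes from (+)-gallocatechin. C3/C4 cis comes from the Z-alkene, C2/C3 trans from the exo approach, the absolute sense from the chiral counteranion, and C3–O from stereoretentive oxidation.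

Key step: step 8

Remark: the target is read as robinetinidol-(4β→6)-gallocatechin, upper unit (2R,3S,4R) with 2,3-trans-3,4-cis substituents and lower unit (2R,3S). (+)-Gallocatechin and (Z)-2-bromovinylboronic acid MIDA ester are taken as purchasable. The antipode of the chiral acid for step 8 is to be fixed by a preliminary screen. "MIDA boryl" means the 6-methyl-4,8-dioxo-1,3,6,2-dioxazaborocan-2-yl group.

**Step 1**
Reactants: 1 3,4,5-tris(benzyloxy)benzaldehyde
Product: 2 3,4,5-tris(benzyloxy)benzaldehyde dimethyl acetal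
Conditions: HC(OMe)3, cat. p-TsOH, MeOH, rt; Et3N quench
Reagents that add atoms: trimethyl orthoformate, COC(OC)OC
Why: Acid-catalysed acetalization, driven by the orthoformate as water scavenger, converts the aldehyde into its dimethyl acetal; no stereocentre is formed.

**Step 2**
Reactants: 2 3,4,5-tris(benzyloxy)benzaldehyde dimethyl acetal; 3 3-(benzyloxy)phenol
Product: 5 racemic O-aryl O-methyl mixed acetal, via α-chloro ether 4 (not isolated)
Conditions: 2, AcCl, CH2Cl2, 0 °C to rt, evaporation; then sodium phenoxide of 3 (NaH, THF, 0 °C), −78 to 0 °C; chromatography on Et3N-deactivated silica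
Reagents that add atoms: none
Why: Acetyl chloride exchanges one methoxy group for chloride (α-chloro ether formation) and the sodium phenoxide displaces the chloride at oxygen (Williamson-type etherification through an SN1-like ion pair) under basic conditions, which avoids acid-promoted Friedel–Crafts C-alkylation of the resorcinol ether; the acetal carbon is formed racemic and is planarized later.

**Step 3**
Reactants: 6 (+)-gallocatechin, (2R,3S)
Product: 7 5,7,3',4',5'-penta-O-benzyl-(+)-gallocatechin
Conditions: BnBr, K2CO3, DMF, 0 °C to rt, argon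
Reagents that add atoms: benzyl bromide, BrCc1ccccc1
Why: Williamson etherification with the weak base K2CO3 should benzylate the five phenols and leave the C3 alcohol, and the mild air-free conditions avoid C2 epimerization and oxidation of the pyrogallol ring.

**Step 4**
Reactants: 7 5,7,3',4',5'-penta-O-benzyl-(+)-gallocatechin
Product: 8 3,5,7,3',4',5'-hexa-O-benzyl-(+)-gallocatechin
Conditions: NaH, BnBr, cat. Bu4NI, THF/DMF, 0 °C to rt
Reagents that add atoms: benzyl bromide, BrCc1ccccc1
Why: Williamson etherification of the secondary alkoxide caps the last hydroxyl so that it cannot trap cations in step 8; C3 keeps its configuration because its C–O bond is not touched.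

**Step 5**
Reactants: 8 3,5,7,3',4',5'-hexa-O-benzyl-(+)-gallocatechin
Product: 9 8-bromo-hexa-O-benzyl-gallocatechin
Conditions: NBS, CH2Cl2, −78 °C to rt
Reagents that add atoms: N-bromosuccinimide, BrN1C(=O)CCC1=O
Why: Electrophilic aromatic bromination of the phloroglucinol ring D should take C8, the less hindered of its two free positions (flanked by one benzyloxy group and the ring oxygen), as is usual for O-benzylated flavan-3-ols; the bromine then blocks C8.

**Step 6**
Reactants: 9 8-bromo-hexa-O-benzyl-gallocatechin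
Product: 10 8-bromo-6-iodo-hexa-O-benzyl-gallocatechin
Conditions: NIS, cat. CF3CO2H, MeCN/CH2Cl2, 0 °C to rt, dark
Reagents that add atoms: N-iodosuccinimide, IN1C(=O)CCC1=O
Why: Electrophilic aromatic iodination should take the only free position left on ring D, C6, which is activated by O5 and O7 (ortho) and O1 (para) and is far more electron-rich than ring B or the benzyl rings.

**Step 7**
Reactants: 10 8-bromo-6-iodo-hexa-O-benzyl-gallocatechin; 11 (Z)-2-bromovinylboronic acid MIDA ester
Product: 14 C6 (Z)-alkenyl MIDA boronate of 8-bromo-hexa-O-benzyl-gallocatechin, via arylmagnesium chloride 12 (not isolated), via arylzinc chloride 13 (not isolated)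
Conditions: iPrMgCl·LiCl, THF, −20 °C; ZnCl2, −20 °C to rt; 11, cat. Pd2(dba)3 (zerovalent palladium), tri(2-furyl)phosphine, THF, rt
Reagents that add atoms: none
Why: Iodine–magnesium exchange is selective for C–I over C–Br, transmetalation gives a tolerant arylzinc, and the Negishi coupling with the alkenyl bromide should retain the Z geometry while the sp3 boron of the MIDA boronate stays inert under anhydrous conditions.

**Step 8**
Reactants: 5 racemic O-aryl O-methyl mixed acetal; 14 C6 (Z)-alkenyl MIDA boronate of 8-bromo-hexa-O-benzyl-gallocatechin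
Product: 17 C3-boryl 4-arylflavan cycloadduct (C2 aryl trans to boron; boron cis to the C4 aryl), via aryl oxocarbenium ion 15 (not isolated), via C4 benzylic cation 16 (not isolated)
Conditions: chiral BINOL-derived imidodiphosphorimidate Brønsted acid (N-triflyl, 3,3'-diaryl; 5 mol %), 5 Å molecular sieves, CHCl3, −40 °C
Reagents that add atoms: none
Why: Proposed new method: the chiral acid protonates the methoxy oxygen of 5 and expels methanol to give the (E)-aryl oxocarbenium ion 15 as an ion pair with the chiral anion, in which O1=C2 and the C8a=C4a bond of the resorcinol ring A form a cationic 2-oxadiene; C3 of 14 (α to boron, β to ring D) adds to C2 and the resulting C4 cation 16, stabilized by the three oxygen atoms of ring D and by the σ(C–B) bond, is captured by C4a. The closest known reactions are the SnCl4-promoted oxa-Povarov reaction of phenol-derived mixed acetals with styrenes, the chiral Brønsted acid catalysed Povarov reaction and Diels–Alder reactions of vinylboronates as enol equivalents, whereas an alkenyl MIDA boronate as the two-carbon partner and anion control of an oxa-Povarov reaction are new. Ring C closes as the second bond of the formal [4+2], an intramolecular Friedel–Crafts alkylation that forms a six-membered ring with the arene bond C4a=C8a inside it (6-endo with respect to the arene). C3 and C4 are set cis by suprafacial addition across the Z-alkene, the cation being attacked anti to the hyperconjugating C–B bond before C3–C4 rotation, and C2 is set trans to C3 by an exo approach that keeps the MIDA cage and the doubly ortho-substituted ring D away from ring A, the same isomer being the one with both large C2 and C3 groups equatorial. The absolute configuration follows from the face of 15 that the chiral anion leaves open, because the gallocatechin stereocentres are too remote to bias the alkene faces. The step needs attack through C3 and not C4 (secured by the 2,4,6-trioxygenated ring D and the β-boron effect, with no heteroatom donor on the alkene), ring closure para and not ortho to the benzyloxy group of ring A (sterics), and no arylation at C8 of ring D (blocked by bromine).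

**Step 9**
Reactants: 17 C3-boryl 4-arylflavan cycloadduct
Product: 18 8'-bromo-deca-O-benzyl-robinetinidol-(4β→6)-gallocatechin with free upper C3–OH
Conditions: 1 M aq NaOH, THF, rt; then 30% aq H2O2, 0 °C to rt
Reagents that add atoms: hydrogen peroxide, OO
Why: Aqueous base removes the MIDA ligand and alkaline hydrogen peroxide oxidizes the boronic acid by 1,2-migration of C3 from boron to oxygen with retention of configuration (organoborane oxidation), which should give the 3S hydroxyl cis to the C4 aryl.

**Step 10**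
Reactants: 18 8'-bromo-deca-O-benzyl-robinetinidol-(4β→6)-gallocatechin
Product: 19 robinetinidol-(4β→6)-gallocatechin (target)
Conditions: H2 (1 atm), Pd(OH)2/C, Et3N, THF/MeOH/H2O, rt; filtration under argon
Reagents that add atoms: none
Why: Catalytic hydrogenolysis over Pd(OH)2/C should cleave the ten O-benzyl groups and the C8–Br bond in one operation, the amine taking up HBr so that the interflavan bond and all stereocentres stay untouched.

**Compound list**
1 | 3,4,5-tris(benzyloxy)benzaldehyde | O=Cc1cc(OCc2ccccc2)c(OCc2ccccc2)c(OCc2ccccc2)c1 | starting material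
2 | 1,2,3-tris(benzyloxy)-5-(dimethoxymethyl)benzene | COC(OC)c1cc(OCc2ccccc2)c(OCc2ccccc2)c(OCc2ccccc2)c1 | intermediate
3 | 3-(benzyloxy)phenol | Oc1cccc(OCc2ccccc2)c1 | starting material
4 | 1,2,3-tris(benzyloxy)-5-[chloro(methoxy)methyl]benzene (racemic, not isolated) | COC(Cl)c1cc(OCc2ccccc2)c(OCc2ccccc2)c(OCc2ccccc2)c1 | intermediate
5 | 1,2,3-tris(benzyloxy)-5-{[3-(benzyloxy)phenoxy](methoxy)methyl}benzene (racemic) | COC(Oc1cccc(OCc2ccccc2)c1)c1cc(OCc2ccccc2)c(OCc2ccccc2)c(OCc2ccccc2)c1 | intermediate
6 | (+)-gallocatechin, (2R,3S)-2-(3,4,5-trihydroxyphenyl)chromane-3,5,7-triol | c1c(O)cc2c(c1O)C[C@H](O)[C@@H](c1cc(O)c(O)c(O)c1)O2 | starting material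
7 | (2R,3S)-5,7-bis(benzyloxy)-2-[3,4,5-tris(benzyloxy)phenyl]chroman-3-ol | c1c(OCc3ccccc3)cc2c(c1OCc1ccccc1)C[C@H](O)[C@@H](c1cc(OCc3ccccc3)c(OCc3ccccc3)c(OCc3ccccc3)c1)O2 | intermediate
8 | (2R,3S)-3,5,7-tris(benzyloxy)-2-[3,4,5-tris(benzyloxy)phenyl]chroman | c1c(OCc3ccccc3)cc2c(c1OCc1ccccc1)C[C@H](OCc1ccccc1)[C@@H](c1cc(OCc3ccccc3)c(OCc3ccccc3)c(OCc3ccccc3)c1)O2 | intermediate
9 | (2R,3S)-3,5,7-tris(benzyloxy)-8-bromo-2-[3,4,5-tris(benzyloxy)phenyl]chroman | c1c(OCc3ccccc3)c(Br)c2c(c1OCc1ccccc1)C[C@H](OCc1ccccc1)[C@@H](c1cc(OCc3ccccc3)c(OCc3ccccc3)c(OCc3ccccc3)c1)O2 | intermediate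
10 | (2R,3S)-3,5,7-tris(benzyloxy)-8-bromo-6-iodo-2-[3,4,5-tris(benzyloxy)phenyl]chroman | Ic1c(OCc3ccccc3)c(Br)c2c(c1OCc1ccccc1)C[C@H](OCc1ccccc1)[C@@H](c1cc(OCc3ccccc3)c(OCc3ccccc3)c(OCc3ccccc3)c1)O2 | intermediate
11 | (Z)-2-bromovinylboronic acid MIDA ester | Br/C=C\[B-]12OC(=O)C[N+]1(C)CC(=O)O2 | starting material
12 | C6 arylmagnesium chloride of 9 (not isolated) | Cl[Mg]c1c(OCc3ccccc3)c(Br)c2c(c1OCc1ccccc1)C[C@H](OCc1ccccc1)[C@@H](c1cc(OCc3ccccc3)c(OCc3ccccc3)c(OCc3ccccc3)c1)O2 | intermediate
13 | C6 arylzinc chloride of 9 (not isolated) | Cl[Zn]c1c(OCc3ccccc3)c(Br)c2c(c1OCc1ccccc1)C[C@H](OCc1ccccc1)[C@@H](c1cc(OCc3ccccc3)c(OCc3ccccc3)c(OCc3ccccc3)c1)O2 | intermediate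
14 | (2R,3S)-3,5,7-tris(benzyloxy)-8-bromo-6-[(Z)-2-(MIDA boryl)ethenyl]-2-[3,4,5-tris(benzyloxy)phenyl]chroman | O=C1C[N+]2(C)CC(=O)O[B-]2(O1)/C=C\c1c(OCc3ccccc3)c(Br)c2c(c1OCc1ccccc1)C[C@H](OCc1ccccc1)[C@@H](c1cc(OCc3ccccc3)c(OCc3ccccc3)c(OCc3ccccc3)c1)O2 | intermediate
15 | (E)-[3-(benzyloxy)phenyl][3,4,5-tris(benzyloxy)benzylidene]oxonium, ion pair with the chiral anion (not isolated) | c1ccccc1COc1cccc(c1)/[O+]=C/c1cc(OCc2ccccc2)c(OCc2ccccc2)c(OCc2ccccc2)c1 | intermediate
16 | open-chain C4 benzylic cation, (2S,3S) at C2 and C3, after C2–C3 bond formation (not isolated) | c5ccccc5COc1cccc(c1)O[C@H](c1cc(OCc5ccccc5)c(OCc5ccccc5)c(OCc5ccccc5)c1)[C@@H]([B-]34OC(=O)C[N+]3(C)CC(=O)O4)[CH+]c1c(OCc5ccccc5)c(Br)c2c(c1OCc1ccccc1)C[C@H](OCc1ccccc1)[C@@H](c1cc(OCc5ccccc5)c(OCc5ccccc5)c(OCc5ccccc5)c1)O2 | intermediate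
17 | (2S,3S,4R)-7-(benzyloxy)-3-(MIDA boryl)-2-[3,4,5-tris(benzyloxy)phenyl]-4-{(2R,3S)-3,5,7-tris(benzyloxy)-8-bromo-2-[3,4,5-tris(benzyloxy)phenyl]chroman-6-yl}chroman (descriptors at C2 changed by boron; spatial arrangement as in the target) | c5ccccc5COc1ccc2c(c1)O[C@H](c1cc(OCc5ccccc5)c(OCc5ccccc5)c(OCc5ccccc5)c1)[C@@H]([B-]34OC(=O)C[N+]3(C)CC(=O)O4)[C@H]2c1c(OCc5ccccc5)c(Br)c2c(c1OCc1ccccc1)C[C@H](OCc1ccccc1)[C@@H](c1cc(OCc5ccccc5)c(OCc5ccccc5)c(OCc5ccccc5)c1)O2 | intermediate
18 | (2R,3S,4R)-7-(benzyloxy)-2-[3,4,5-tris(benzyloxy)phenyl]-4-{(2R,3S)-3,5,7-tris(benzyloxy)-8-bromo-2-[3,4,5-tris(benzyloxy)phenyl]chroman-6-yl}chroman-3-ol | c5ccccc5COc1ccc2c(c1)O[C@H](c1cc(OCc5ccccc5)c(OCc5ccccc5)c(OCc5ccccc5)c1)[C@@H](O)[C@H]2c1c(OCc5ccccc5)c(Br)c2c(c1OCc1ccccc1)C[C@H](OCc1ccccc1)[C@@H](c1cc(OCc5ccccc5)c(OCc5ccccc5)c(OCc5ccccc5)c1)O2 | intermediate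
19 | robinetinidol-(4β→6)-gallocatechin, upper unit (2R,3S,4R), lower unit (2R,3S) | Oc1ccc2c(c1)O[C@H](c1cc(O)c(O)c(O)c1)[C@@H](O)[C@H]2c1c(O)cc2c(c1O)C[C@H](O)[C@@H](c1cc(O)c(O)c(O)c1)O2 | target

**Totals**
Total step count: 10. Longest linear sequence: 8 steps (steps 3 to 10, from (+)-gallocatechin).

**Steps most likely to fail**

Step 8 (Proposed new method). The C4 cation may lose its boron group or a proton instead of closing ring C. Reversible protonation of the alkene may erode the Z geometry. The chiral anion may discriminate the faces poorly, or the alkene may react through its other terminus. The fallback sets out from 9 and comes back at 18, using known chemistry. Commercial (+)-dihydrorobinetin, (2R,3R), Oc1ccc2c(c1)O[C@H](c1cc(O)c(O)c(O)c1)[C@@H](O)C2=O, is benzylated at its four phenols (BnBr, K2CO3, DMF) to 7,3',4',5'-tetra-O-benzyl-dihydrorobinetin F1. NaBH4 (THF/EtOH, 0 °C) reduces the C4 ketone to the 2,3-trans-flavan-3,4-diol F2. Ionization of the C4 hydroxyl of F2 with BF3·OEt2 (CH2Cl2, −78 to −20 °C) in the presence of 9 gives the benzylic C4 cation, which C6 of 9 captures in a Friedel–Crafts alkylation (C8 is blocked by bromine); this is the classical flavan-3,4-diol/flavan-3-ol condensation. Attack on both faces of the cation is expected, so 18 (3,4-cis) would have to be separated from its C4 epimer by chromatography.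

Step 7. The iodine–magnesium exchange or the transmetalation at the doubly ortho-substituted aryl metal may be slow. Oxidative addition into the C8–Br bond or Z/E isomerization may compete. The fallback sets out from 10 and comes back at 14. Sonogashira coupling of 10 with commercial ethynylboronic acid MIDA ester, C#C[B-]12OC(=O)C[N+]1(C)CC(=O)O2, (Pd(PPh3)2Cl2, CuI, Et3N, DMF, rt) should give the alkynyl MIDA boronate F3. Its cis-semihydrogenation (H2, Pd/CaCO3 poisoned with Pb(OAc)2, quinoline, EtOAc) should then give 14.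

Step 10. The amine may slow hydrogenolysis of the aliphatic benzyl ether, and bromide may poison the catalyst. Long exposure may cleave the benzylic C2–O bonds, and the pyrogallol rings may oxidize in air during isolation. The fallback sets out from 18 and comes back at 19. Radical-chain debromination (Bu3SnH, AIBN, toluene, 90 °C) should give the bromine-free deca-O-benzyl ether F4. Amine-free hydrogenolysis (H2, Pd(OH)2/C, THF/MeOH, rt) should then give 19.

**Further compounds**
F1 | step 8 | (2R,3R)-7-(benzyloxy)-3-hydroxy-2-[3,4,5-tris(benzyloxy)phenyl]chroman-4-one | c5ccccc5COc1ccc2c(c1)O[C@H](c1cc(OCc5ccccc5)c(OCc5ccccc5)c(OCc5ccccc5)c1)[C@@H](O)C2=O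
F2 | step 8 | (2R,3S,4R)-7-(benzyloxy)-2-[3,4,5-tris(benzyloxy)phenyl]chromane-3,4-diol | c5ccccc5COc1ccc2c(c1)O[C@H](c1cc(OCc5ccccc5)c(OCc5ccccc5)c(OCc5ccccc5)c1)[C@@H](O)[C@@H]2O
F3 | step 7 | (2R,3S)-3,5,7-tris(benzyloxy)-8-bromo-6-[(MIDA boryl)ethynyl]-2-[3,4,5-tris(benzyloxy)phenyl]chroman | O=C1C[N+]2(C)CC(=O)O[B-]2(O1)C#Cc1c(OCc3ccccc3)c(Br)c2c(c1OCc1ccccc1)C[C@H](OCc1ccccc1)[C@@H](c1cc(OCc3ccccc3)c(OCc3ccccc3)c(OCc3ccccc3)c1)O2
F4 | step 10 | (2R,3S,4R)-7-(benzyloxy)-2-[3,4,5-tris(benzyloxy)phenyl]-4-{(2R,3S)-3,5,7-tris(benzyloxy)-2-[3,4,5-tris(benzyloxy)phenyl]chroman-6-yl}chroman-3-ol | c5ccccc5COc1ccc2c(c1)O[C@H](c1cc(OCc5ccccc5)c(OCc5ccccc5)c(OCc5ccccc5)c1)[C@@H](O)[C@H]2c1c(OCc5ccccc5)cc2c(c1OCc1ccccc1)C[C@H](OCc1ccccc1)[C@@H](c1cc(OCc5ccccc5)c(OCc5ccccc5)c(OCc5ccccc5)c1)O2
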